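## Retrosynthetic overview

- Ring numbering: C1 (stereocentre), C2, C3=C4 (CH2OH on C4), C5, C6, C7=C8 (CH3), C9, C10, C11=C12 (CH3), C13, C14; C15 is the exocyclic =CH2-bearing carbon. The strategy rests on C1: the only stereocentre, a lone methine carrying the two ring CH2 arms C2 and C14 and the 1,1-disubstituted alkenyl carbon C15, the pattern left by a secondary boronic ester alkenylated with retention.
- The only ring (14-membered) is formed late, at C5–C6, by intramolecular alkylation of an allylic sulfone anion (C6) with a Baylis–Hillman-derived allylic bromide (C3 aldehyde + methyl acrylate). Ester reduction and desulfonylation finish the synthesis.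
- C1–C14 and C1–C15 are made in one pot from a lithiated C1–C3 carbamate, a C6–C14 pinacol boronic ester and a C15 alkenyllithium.
- Fragments: nerol gives the boronic ester (silylation, allylic oxidation, bromination, one-carbon borylmethylation); propane-1,3-diol gives the carbamate; 6-methylhept-5-en-2-one gives the trisylhydrazone for the Shapiro reaction.

Key step: step 8

Remark: CIP analysis of the target gives R at C1, which requires (+)-sparteine; (+)-sparteine, bis(pinacolato)diborylmethane and 2,4,6-triisopropylbenzenesulfonohydrazide are taken as commercial reagents.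

## Route

Step 1
Reactants: 1 nerol
Product: 2 tert-butyl{[(2Z)-3,7-dimethylocta-2,6-dien-1-yl]oxy}dimethylsilane (neryl TBS ether)
Conditions: TBSCl, imidazole, DMF, rt
Reagents that add atoms: tert-butyldimethylsilyl chloride, CC(C)(C)[Si](C)(C)Cl
Why: Imidazole-mediated silylation of a primary allylic alcohol is routine and leaves the Z alkene (later C7=C8) untouched.

Step 2
Reactants: 2 neryl TBS ether
Product: 4 (2E,6Z)-8-(tert-butyldimethylsilyloxy)-2,6-dimethylocta-2,6-dien-1-ol, via over-oxidised enal 3 (not isolated)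
Conditions: SeO2 (cat.), tBuOOH, salicylic acid (cat.), CH2Cl2, rt; then NaBH4, MeOH, 0 °C
Reagents that add atoms: selenium dioxide, O=[Se]=O (delivers the oxygen and is regenerated by tert-butyl hydroperoxide, CC(C)(C)OO)
Why: Riley-type allylic oxidation (ene reaction, then [2,3]-sigmatropic shift) should attack the more electron-rich terminal alkene at its E-methyl group and give the E allylic alcohol (later C11=C12, C13), with borohydride returning any enal 3 to 4.

Step 3
Reactants: 4 allylic alcohol
Product: 5 {[(2Z,6E)-8-bromo-3,7-dimethylocta-2,6-dien-1-yl]oxy}(tert-butyl)dimethylsilane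
Conditions: CBr4, PPh3, CH2Cl2, 0 °C
Reagents that add atoms: carbon tetrabromide, BrC(Br)(Br)Br
Why: Appel bromination of a primary allylic alcohol should proceed by SN2 at carbon without allylic transposition or change of alkene geometry, and the silyl ether is inert.

Step 4
Reactants: 5 allylic bromide
Product: 6 tert-butyldimethyl{[(2Z,6E)-3,7-dimethyl-9-(4,4,5,5-tetramethyl-1,3,2-dioxaborolan-2-yl)nona-2,6-dien-1-yl]oxy}silane (C6–C14 boronic ester)
Conditions: CH2(Bpin)2, NaOtBu, THF, 0 °C → rt
Reagents that add atoms: bis(pinacolato)diborylmethane, CC1(C)OB(CB2OC(C)(C)C(C)(C)O2)OC1(C)C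
Why: In this deborylative alkylation, tert-butoxide should release the α-boryl carbanion from the geminal diboronate, and this carbanion should displace the primary allylic bromide by SN2, adding C14 with its boron in one operation without a π-allyl intermediate, so both alkene geometries are kept.

Step 5
Reactants: 7 propane-1,3-diol
Product: 8 3-(triisopropylsilyloxy)propan-1-ol
Conditions: NaH (1 equiv), THF, rt; then TIPSCl
Reagents that add atoms: triisopropylsilyl chloride, CC(C)[Si](Cl)(C(C)C)C(C)C
Why: Monosilylation of a symmetrical diol through its sparingly soluble monosodium alkoxide is a standard way to desymmetrise 1,n-diols.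

Step 6
Reactants: 8 3-(triisopropylsilyloxy)propan-1-ol
Product: 9 3-(triisopropylsilyloxy)propyl N,N-diisopropylcarbamate (C1–C3 unit)
Conditions: iPr2NCOCl, Et3N, CH2Cl2, reflux
Reagents that add atoms: N,N-diisopropylcarbamoyl chloride, CC(C)N(C(C)C)C(Cl)=O
Why: Acyl substitution at the carbamoyl chloride should give the hindered carbamate that directs and stabilises α-lithiation.

Step 7
Reactants: 10 6-methylhept-5-en-2-one
Product: 11 N'-(6-methylhept-5-en-2-ylidene)-2,4,6-triisopropylbenzenesulfonohydrazide (trisylhydrazone, mainly E)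
Conditions: 2,4,6-triisopropylbenzenesulfonohydrazide, MeOH, HCl (cat.), rt
Reagents that add atoms: 2,4,6-triisopropylbenzenesulfonohydrazide, CC(C)c1cc(C(C)C)c(S(=O)(=O)NN)c(C(C)C)c1
Why: Condensation of a methyl ketone with the arenesulfonyl hydrazide should give the crystalline hydrazone needed for a Shapiro reaction.

Step 8
Reactants: 9 carbamate; 6 C6–C14 boronic ester; 11 trisylhydrazone
Product: 18 (2Z,6E,10R)-1-(tert-butyldimethylsilyloxy)-3,7,15-trimethyl-11-methylidene-10-[2-(triisopropylsilyloxy)ethyl]hexadeca-2,6,14-triene (acyclic C3–C1–C14–C6 tetraene, C1 set), via lithiated carbamate 12 (not isolated), via boronate complex 13 (not isolated), via secondary boronic ester 14 (not isolated), via alkenyllithium 15 (not isolated), via alkenylboronate complex 16 (not isolated), via iodo boronic ester 17 (not isolated)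
Conditions: 9 (1.3 equiv), (+)-sparteine, sBuLi, Et2O, −78 °C, 5 h; 6, −78 °C, 1 h, then 40 °C, 16 h; THF, −78 °C, then 15 [second flask: 11, nBuLi (2 equiv), THF, −78 → 0 °C] (3 equiv); I2, MeOH/THF, −78 °C; NaOMe, MeOH, −78 °C → rt
Reagents that add atoms: none
Why: sBuLi·(+)-sparteine should remove the pro-R hydrogen at C1 of 9 to give the configurationally stable lithiated carbamate 12, which adds to the boron of 6 with retention (13), and antiperiplanar 1,2-shift of the C14 alkyl group expels the carbamate with inversion at C1 to give secondary boronic ester 14. Alkenyllithium 15, made by Shapiro reaction of 11, then forms boronate 16, iodine opens it through an iodonium ion with 1,2-shift of C1 onto C15 with retention (17), and methoxide triggers anti elimination of boron and iodine to leave the 1,1-disubstituted alkene. The closest known reactions are the lithiation–borylation of sparteine-complexed lithiated primary alkyl carbamates with primary pinacol boronic esters and the Zweifel olefination of secondary boronic esters with 1-substituted alkenyllithiums, here run one after the other in the same vessel. No ring is closed in this step. The single new stereocentre C1 is fixed as R by the reagent, that is by the (+)-enantiomer of sparteine in the deprotonation, and is carried through the stereospecific retention–inversion–retention sequence. The step needs selection between the enantiotopic C1 protons, complete boronate formation before warming, and iodination of the alkenylboronate in preference to the isolated alkenes; this is secured because both partners carry only silyl ethers and unactivated trisubstituted alkenes, the γ-silyloxy group is too poor a leaving group for 1,3-elimination, and the boronate alkene is far more nucleophilic toward iodine than the others.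

Step 9
Reactants: 18 bis-silyl ether
Product: 19 (2Z,6E,10R)-3,7,15-trimethyl-11-methylidene-10-[2-(triisopropylsilyloxy)ethyl]hexadeca-2,6,14-trien-1-ol (C6 alcohol)
Conditions: PPTS, MeOH/CH2Cl2, rt
Reagents that add atoms: none
Why: Acid-catalysed methanolysis should cleave the less hindered allylic primary tert-butyldimethylsilyl ether well before the bulkier triisopropylsilyl ether, a standard differentiation of these two groups.

Step 10
Reactants: 19 C6 alcohol
Product: 20 {[(3R,6E,10Z)-12-chloro-6,10-dimethyl-3-(6-methylhepta-1,5-dien-2-yl)dodeca-6,10-dien-1-yl]oxy}triisopropylsilane (C6 chloride)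
Conditions: NCS, Me2S, CH2Cl2, −20 → 0 °C
Reagents that add atoms: N-chlorosuccinimide, O=C1CCC(=O)N1Cl
Why: Corey–Kim chlorination converts allylic alcohols into chlorides under neutral conditions by SN2 collapse of the alkoxysulfonium chloride, without transposition and with the Z geometry of C7=C8 kept.

Step 11
Reactants: 20 C6 chloride
Product: 21 triisopropyl{[(3R,6E,10Z)-6,10-dimethyl-3-(6-methylhepta-1,5-dien-2-yl)-12-(phenylsulfonyl)dodeca-6,10-dien-1-yl]oxy}silane (C6 sulfone)
Conditions: PhSO2Na, DMF, rt
Reagents that add atoms: sodium benzenesulfinate, [Na+].[O-]S(=O)c1ccccc1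
Why: S-Alkylation of the sulfinate by SN2 at the primary allylic chloride should give the allylic phenyl sulfone that will acidify C6.

Step 12
Reactants: 21 C6 sulfone
Product: 22 (3R,6E,10Z)-6,10-dimethyl-3-(6-methylhepta-1,5-dien-2-yl)-12-(phenylsulfonyl)dodeca-6,10-dien-1-ol (C3 alcohol)
Conditions: TBAF, AcOH, THF, rt
Reagents that add atoms: none
Why: Fluoride cleaves the triisopropylsilyl ether, and the acetic acid buffer should keep the medium from isomerising the base-sensitive allylic sulfone.

Step 13
Reactants: 22 C3 alcohol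
Product: 23 (3R,6E,10Z)-6,10-dimethyl-3-(6-methylhepta-1,5-dien-2-yl)-12-(phenylsulfonyl)dodeca-6,10-dienal (C3 aldehyde)
Conditions: Dess–Martin periodinane, CH2Cl2, 0 °C → rt
Reagents that add atoms: none
Why: Dess–Martin oxidation should give the aldehyde without touching the alkenes or the sulfone, and C1, being β to the carbonyl, cannot epimerise.

Step 14
Reactants: 23 C3 aldehyde
Product: 24 methyl (5R,8E,12Z)-3-hydroxy-8,12-dimethyl-2-methylidene-5-(6-methylhepta-1,5-dien-2-yl)-14-(phenylsulfonyl)tetradeca-8,12-dienoate (both C3 epimers)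
Conditions: methyl acrylate (excess), DABCO (1 equiv), MeOH, rt, several days
Reagents that add atoms: methyl acrylate, C=CC(=O)OC
Why: The Morita–Baylis–Hillman reaction of an unhindered aliphatic aldehyde should add C4 with its ester and the future C5; the carbinol configuration is irrelevant because it is lost in step 15.

Step 15
Reactants: 24 Baylis–Hillman adduct
Product: 25 methyl (2Z,5R,8E,12Z)-2-(bromomethyl)-8,12-dimethyl-5-(6-methylhepta-1,5-dien-2-yl)-14-(phenylsulfonyl)tetradeca-2,8,12-trienoate
Conditions: NBS, Me2S, CH2Cl2, 0 °C → rt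
Reagents that add atoms: N-bromosuccinimide, O=C1CCC(=O)N1Br
Why: Corey–Kim activation of the Baylis–Hillman alcohol followed by SN2′ delivery of bromide should give the thermodynamically preferred 2-(bromomethyl)enoate with C2 cis to CH2Br and trans to the ester, the geometry C3=C4 has in the target.

Step 16
Reactants: 25 allylic bromide
Product: 26 methyl (1R,3E,7Z,11E)-8,12-dimethyl-1-(6-methylhepta-1,5-dien-2-yl)-6-(phenylsulfonyl)cyclotetradeca-3,7,11-triene-4-carboxylate (ring numbering of the overview; both C6 epimers)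
Conditions: LiN(SiMe3)2 (1.05 equiv) added slowly, THF (0.002 M), −78 → 0 °C
Reagents that add atoms: none
Why: The α-sulfonyl allylic carbanion at C6 should displace the primary allylic bromide at C5 by intramolecular exo-tet SN2 alkylation under high dilution, closing the 14-membered ring as in classical sulfur-stabilised carbanion macrocyclisations of cembranoids; the C6 configuration is uncontrolled and is erased in step 18.

Step 17
Reactants: 26 macrocyclic sulfone ester
Product: 27 [(1R,3E,7Z,11E)-8,12-dimethyl-1-(6-methylhepta-1,5-dien-2-yl)-6-(phenylsulfonyl)cyclotetradeca-3,7,11-trien-4-yl]methanol (ring numbering of the overview; both C6 epimers)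
Conditions: iBu2AlH, CH2Cl2, −78 °C; Rochelle salt work-up
Reagents that add atoms: none
Why: 1,2-Reduction of the conjugated methyl ester by the aluminium hydride should give the allylic alcohol without touching the sulfone or the alkene geometries.

Step 18
Reactants: 27 macrocyclic sulfone alcohol
Product: 28 CNP0217603.1, [(1R,3E,7Z,11E)-8,12-dimethyl-1-(6-methylhepta-1,5-dien-2-yl)cyclotetradeca-3,7,11-trien-4-yl]methanol (ring numbering of the overview)
Conditions: PdCl2(dppp) (cat.), LiBHEt3, THF, 0 °C
Reagents that add atoms: none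
Why: Palladium-catalysed reductive desulfonylation of an allylic sulfone should proceed through a π-allyl complex that takes hydride at the less substituted terminus C6, so C7=C8 should stay in place and keep its Z geometry.

## Compound list

1 | nerol, (2Z)-3,7-dimethylocta-2,6-dien-1-ol | CC(C)=CCC/C(C)=C\CO | starting material
2 | tert-butyl{[(2Z)-3,7-dimethylocta-2,6-dien-1-yl]oxy}dimethylsilane | CC(C)=CCC/C(C)=C\CO[Si](C)(C)C(C)(C)C | intermediate
3 | (2E,6Z)-8-(tert-butyldimethylsilyloxy)-2,6-dimethylocta-2,6-dienal | O=C/C(C)=C/CC/C(C)=C\CO[Si](C)(C)C(C)(C)C | intermediate (not isolated)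
4 | (2E,6Z)-8-(tert-butyldimethylsilyloxy)-2,6-dimethylocta-2,6-dien-1-ol | OC/C(C)=C/CC/C(C)=C\CO[Si](C)(C)C(C)(C)C | intermediate
5 | {[(2Z,6E)-8-bromo-3,7-dimethylocta-2,6-dien-1-yl]oxy}(tert-butyl)dimethylsilane | BrC/C(C)=C/CC/C(C)=C\CO[Si](C)(C)C(C)(C)C | intermediate
6 | tert-butyldimethyl{[(2Z,6E)-3,7-dimethyl-9-(4,4,5,5-tetramethyl-1,3,2-dioxaborolan-2-yl)nona-2,6-dien-1-yl]oxy}silane | CC1(C)OB(CC/C(C)=C/CC/C(C)=C\CO[Si](C)(C)C(C)(C)C)OC1(C)C | intermediate
7 | propane-1,3-diol | OCCCO | starting material
8 | 3-(triisopropylsilyloxy)propan-1-ol | OCCCO[Si](C(C)C)(C(C)C)C(C)C | intermediate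
9 | 3-(triisopropylsilyloxy)propyl N,N-diisopropylcarbamate | CC(C)N(C(C)C)C(=O)OCCCO[Si](C(C)C)(C(C)C)C(C)C | intermediate
10 | 6-methylhept-5-en-2-one | CC(=O)CCC=C(C)C | starting material
11 | N'-(6-methylhept-5-en-2-ylidene)-2,4,6-triisopropylbenzenesulfonohydrazide (E shown) | C/C(CCC=C(C)C)=N\NS(=O)(=O)c1c(C(C)C)cc(C(C)C)cc1C(C)C | intermediate
12 | (R)-1-lithio-3-(triisopropylsilyloxy)propyl N,N-diisopropylcarbamate, (+)-sparteine complex (ligand not drawn) | [Li][C@@H](OC(=O)N(C(C)C)C(C)C)CCO[Si](C(C)C)(C(C)C)C(C)C | intermediate (not isolated)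
13 | lithium boronate complex from 12 and 6 (R at C1) | [Li+].CC(C)N(C(C)C)C(=O)O[C@@H](CCO[Si](C(C)C)(C(C)C)C(C)C)[B-]1(CC/C(C)=C/CC/C(C)=C\CO[Si](C)(C)C(C)(C)C)OC(C)(C)C(C)(C)O1 | intermediate (not isolated)
14 | tert-butyldimethyl{[(2Z,6E,10R)-3,7-dimethyl-10-(4,4,5,5-tetramethyl-1,3,2-dioxaborolan-2-yl)-12-(triisopropylsilyloxy)dodeca-2,6-dien-1-yl]oxy}silane (secondary boronic ester, boron on C1) | CC1(C)OB([C@@H](CCO[Si](C(C)C)(C(C)C)C(C)C)CC/C(C)=C/CC/C(C)=C\CO[Si](C)(C)C(C)(C)C)OC1(C)C | intermediate (not isolated)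
15 | 6-methylhepta-1,5-dien-2-yllithium | [Li]C(=C)CCC=C(C)C | intermediate (not isolated)
16 | lithium alkenylboronate complex from 14 and 15 | [Li+].C=C(CCC=C(C)C)[B-]1([C@@H](CCO[Si](C(C)C)(C(C)C)C(C)C)CC/C(C)=C/CC/C(C)=C\CO[Si](C)(C)C(C)(C)C)OC(C)(C)C(C)(C)O1 | intermediate (not isolated)
17 | β-iodoalkyl boronic ester after 1,2-shift of C1 to C15 (both C15 epimers) | ICC(CCC=C(C)C)(B1OC(C)(C)C(C)(C)O1)[C@@H](CCO[Si](C(C)C)(C(C)C)C(C)C)CC/C(C)=C/CC/C(C)=C\CO[Si](C)(C)C(C)(C)C | intermediate (not isolated)
18 | (2Z,6E,10R)-1-(tert-butyldimethylsilyloxy)-3,7,15-trimethyl-11-methylidene-10-[2-(triisopropylsilyloxy)ethyl]hexadeca-2,6,14-triene | C=C(CCC=C(C)C)[C@@H](CCO[Si](C(C)C)(C(C)C)C(C)C)CC/C(C)=C/CC/C(C)=C\CO[Si](C)(C)C(C)(C)C | intermediate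
19 | (2Z,6E,10R)-3,7,15-trimethyl-11-methylidene-10-[2-(triisopropylsilyloxy)ethyl]hexadeca-2,6,14-trien-1-ol | C=C(CCC=C(C)C)[C@@H](CCO[Si](C(C)C)(C(C)C)C(C)C)CC/C(C)=C/CC/C(C)=C\CO | intermediate
20 | {[(3R,6E,10Z)-12-chloro-6,10-dimethyl-3-(6-methylhepta-1,5-dien-2-yl)dodeca-6,10-dien-1-yl]oxy}triisopropylsilane | C=C(CCC=C(C)C)[C@@H](CCO[Si](C(C)C)(C(C)C)C(C)C)CC/C(C)=C/CC/C(C)=C\CCl | intermediate
21 | triisopropyl{[(3R,6E,10Z)-6,10-dimethyl-3-(6-methylhepta-1,5-dien-2-yl)-12-(phenylsulfonyl)dodeca-6,10-dien-1-yl]oxy}silane | C=C(CCC=C(C)C)[C@@H](CCO[Si](C(C)C)(C(C)C)C(C)C)CC/C(C)=C/CC/C(C)=C\CS(=O)(=O)c1ccccc1 | intermediate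
22 | (3R,6E,10Z)-6,10-dimethyl-3-(6-methylhepta-1,5-dien-2-yl)-12-(phenylsulfonyl)dodeca-6,10-dien-1-ol | C=C(CCC=C(C)C)[C@@H](CCO)CC/C(C)=C/CC/C(C)=C\CS(=O)(=O)c1ccccc1 | intermediate
23 | (3R,6E,10Z)-6,10-dimethyl-3-(6-methylhepta-1,5-dien-2-yl)-12-(phenylsulfonyl)dodeca-6,10-dienal | C=C(CCC=C(C)C)[C@@H](CC=O)CC/C(C)=C/CC/C(C)=C\CS(=O)(=O)c1ccccc1 | intermediate
24 | methyl (5R,8E,12Z)-3-hydroxy-8,12-dimethyl-2-methylidene-5-(6-methylhepta-1,5-dien-2-yl)-14-(phenylsulfonyl)tetradeca-8,12-dienoate (C3 epimers) | C=C(CCC=C(C)C)[C@@H](CC(O)C(=C)C(=O)OC)CC/C(C)=C/CC/C(C)=C\CS(=O)(=O)c1ccccc1 | intermediate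
25 | methyl (2Z,5R,8E,12Z)-2-(bromomethyl)-8,12-dimethyl-5-(6-methylhepta-1,5-dien-2-yl)-14-(phenylsulfonyl)tetradeca-2,8,12-trienoate | C=C(CCC=C(C)C)[C@@H](C/C=C(\CBr)C(=O)OC)CC/C(C)=C/CC/C(C)=C\CS(=O)(=O)c1ccccc1 | intermediate
26 | methyl (1R,3E,7Z,11E)-8,12-dimethyl-1-(6-methylhepta-1,5-dien-2-yl)-6-(phenylsulfonyl)cyclotetradeca-3,7,11-triene-4-carboxylate (overview numbering; C6 epimers) | C=C(CCC=C(C)C)[C@H]1C/C=C(/C(=O)OC)CC(S(=O)(=O)c2ccccc2)/C=C(/C)CC/C=C(\C)CC1 | intermediate
27 | [(1R,3E,7Z,11E)-8,12-dimethyl-1-(6-methylhepta-1,5-dien-2-yl)-6-(phenylsulfonyl)cyclotetradeca-3,7,11-trien-4-yl]methanol (overview numbering; C6 epimers) | C=C(CCC=C(C)C)[C@H]1C/C=C(/CO)CC(S(=O)(=O)c2ccccc2)/C=C(/C)CC/C=C(\C)CC1 | intermediate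
28 | CNP0217603.1, [(1R,3E,7Z,11E)-8,12-dimethyl-1-(6-methylhepta-1,5-dien-2-yl)cyclotetradeca-3,7,11-trien-4-yl]methanol (overview numbering) | C=C(CCC=C(C)C)[C@H]1C/C=C(/CO)CC/C=C(/C)CC/C=C(\C)CC1 | target

## Step count and risks

Total step count: 18. Longest linear sequence: 15 steps (nerol through steps 1–4, step 8, steps 9–18).

The three steps most likely to fail:

**Step 8 (three-component pot).** The deprotonation may be incomplete, or the first boronate may revert instead of rearranging on warming. In the unpurified mixture the sparteine, lithium carbamate and lithium sulfinate may consume alkenyllithium and iodine, so that the second boronate forms only in part or the isolated alkenes are iodinated. The fallback sets out from 9, 6 and 11 and comes back at 18, and gives up the single pot. Lithiation–borylation of 9 with 6 is run alone and the secondary boronic ester 14 is isolated by chromatography, which removes the amine and salts and allows its enantiomeric purity to be checked. Separately, the Shapiro intermediate from 11 is quenched with iodine to give 2-iodo-6-methylhepta-1,5-diene F1, which is purified. Lithium–iodine exchange of F1 with tBuLi (2 equiv, THF, −78 °C) then gives salt-free 15, which is combined with purified 14 in a conventional Zweifel olefination (I2, then NaOMe/MeOH) to give 18.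

**Step 16 (macrocyclisation at C5–C6).** The sulfonyl carbanion may alkylate intermolecularly (oligomers) or attack C3 in SN2′ fashion to close a 12-membered ring, and the amide base may dehydrobrominate the bromomethyl enoate instead of deprotonating C6. The fallback sets out from sulfone 21 and comes back at 26; it forms C5–C6 intermolecularly and closes the ring at C3=C4 instead. Sulfone 21 is deprotonated (LiN(SiMe3)2, THF, −78 °C) and added in a Michael reaction to trimethyl 2-phosphonoacrylate to give methyl (5Z,9E,13R)-2-(dimethoxyphosphoryl)-6,10-dimethyl-13-(6-methylhepta-1,5-dien-2-yl)-4-(phenylsulfonyl)-15-(triisopropylsilyloxy)pentadeca-5,9-dienoate F2. TBAF/AcOH gives the 15-hydroxy compound F3 and Dess–Martin oxidation the 15-oxo compound F4. Intramolecular Horner–Wadsworth–Emmons olefination of F4 (LiCl, DBU, MeCN, high dilution) should then close the 14-membered ring E-selectively, with the ester trans to C2, to give 26.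

**Step 14 (Baylis–Hillman reaction).** Addition of the amine–acrylate zwitterion to the lipophilic β-branched aldehyde may be so slow that acrylate oligomerisation and aldehyde self-condensation take over. The fallback sets out from aldehyde 23 and comes back at 24. Methyl propiolate is hydroaluminated with iBu2AlH in the presence of N-methylmorpholine N-oxide (THF, 0 °C) to give [1-(methoxycarbonyl)ethenyl]diisobutylalane F5, a preformed α-acrylate anion equivalent. Addition of F5 to 23 (vinylalumination) gives 24 directly.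

## Further compounds

F1 | step 8 | 2-iodo-6-methylhepta-1,5-diene | C=C(I)CCC=C(C)C
F2 | step 16 | methyl (5Z,9E,13R)-2-(dimethoxyphosphoryl)-6,10-dimethyl-13-(6-methylhepta-1,5-dien-2-yl)-4-(phenylsulfonyl)-15-(triisopropylsilyloxy)pentadeca-5,9-dienoate | C=C(CCC=C(C)C)[C@@H](CCO[Si](C(C)C)(C(C)C)C(C)C)CC/C(C)=C/CC/C(C)=C\C(CC(C(=O)OC)P(=O)(OC)OC)S(=O)(=O)c1ccccc1
F3 | step 16 | methyl (5Z,9E,13R)-2-(dimethoxyphosphoryl)-15-hydroxy-6,10-dimethyl-13-(6-methylhepta-1,5-dien-2-yl)-4-(phenylsulfonyl)pentadeca-5,9-dienoate | C=C(CCC=C(C)C)[C@@H](CCO)CC/C(C)=C/CC/C(C)=C\C(CC(C(=O)OC)P(=O)(OC)OC)S(=O)(=O)c1ccccc1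
F4 | step 16 | methyl (5Z,9E,13R)-2-(dimethoxyphosphoryl)-6,10-dimethyl-13-(6-methylhepta-1,5-dien-2-yl)-15-oxo-4-(phenylsulfonyl)pentadeca-5,9-dienoate | C=C(CCC=C(C)C)[C@@H](CC=O)CC/C(C)=C/CC/C(C)=C\C(CC(C(=O)OC)P(=O)(OC)OC)S(=O)(=O)c1ccccc1
F5 | step 14 | [1-(methoxycarbonyl)ethenyl]diisobutylalane | COC(=O)C(=C)[Al](CC(C)C)CC(C)C
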